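**Plan**

- Numbering: the phenol carbon is C1, bromine sits on C2, C3 and C6, CH2OH on C4 and H on C5.
- Retrosynthesis: the C1–OH bond is traced back to a C1–Br bond, exchanged by SNAr while the C4 substituent is a formyl group; the benzene ring is then cut at C3–C4 and C5–C6.
- Enabling feature: C6–C1–C2–C3 is an unbroken row of four heteroatom-bearing ring carbons, which is the diene of the symmetric tetrabromothiophene 1,1-dioxide, and C4–C5 (one CH2OH, one H) is the terminal alkyne propargyl alcohol.
- Forward order: sulfur oxidation of tetrabromothiophene; [4+2] cycloaddition and SO2 loss build the only ring; then alcohol to aldehyde, bromine-to-methoxy exchange para to the formyl group, O-demethylation and reduction.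
- Stereochemistry: the target has no stereocentre; the bridgehead centres of the transient cycloadduct vanish on aromatisation, and regiochemistry rests on the symmetry of the diene and on para activation by the formyl group.

Key step: step 2

**Route**

Step 1
Reactants: 1 tetrabromothiophene
Product: 3 tetrabromothiophene 1,1-dioxide, via tetrabromothiophene 1-oxide 2 (not isolated)
Conditions: CF3CO3H [from 50% aq. H2O2 and (CF3CO)2O], CH2Cl2, 0 °C to rt
Reagents that add atoms: trifluoroperacetic acid, OOC(=O)C(F)(F)F, the oxygen donor, made in the flask from hydrogen peroxide, OO, and trifluoroacetic anhydride, O=C(OC(=O)C(F)(F)F)C(F)(F)F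
Why: Sulfide-to-sulfone oxidation with the strongly electrophilic trifluoroperacetic acid should overcome the low nucleophilicity of the sulfur in this tetrahalogenated thiophene, the S-oxide 2 being oxidised further faster than it can dimerise, and the four bromines shield the resulting diene 3 from self-cycloaddition.

Step 2
Reactants: 3 tetrabromothiophene 1,1-dioxide; 4 propargyl alcohol
Product: 6 (2,3,4,5-tetrabromophenyl)methanol, via bridged sulfone cycloadduct 5 (not isolated)
Conditions: 4 (3 equiv), toluene, 100 °C, sealed tube
Reagents that add atoms: none
Why: The LUMO of the non-aromatic, electron-poor sulfone diene 3 should combine with the HOMO of the alkyne 4 in a concerted inverse-electron-demand Diels–Alder reaction that forms the C3–C4 and C5–C6 bonds of the target at the two brominated diene termini and gives the bridged sulfone 5. The bridge then leaves as SO2 in a thermally allowed cheletropic retro-[4+1] process, driven by formation of the benzene ring and of a gas. The closest known reaction type is the cycloaddition/SO2-extrusion sequence of tetrahalothiophene 1,1-dioxides with alkynes, which delivers 1,2,3,4-tetrahaloarenes. The one ring, the six-membered carbocycle, is closed by the intermolecular [4+2] cycloaddition, both ring bonds arising in the same event, and becomes aromatic on loss of the one-atom bridge. No stereocentre is set, because the two bridgehead centres of racemic 5 are erased by the extrusion. Regioselectivity is not an issue since the C2v-symmetric diene gives the same arene from either orientation of the alkyne, so only chemoselectivity is needed: neutral, base-free conditions keep the hydroxyl group from adding to the sulfone diene, and an excess of alkyne lets the cycloaddition outrun thermal decay of 3.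

Step 3
Reactants: 6 (2,3,4,5-tetrabromophenyl)methanol
Product: 7 2,3,4,5-tetrabromobenzaldehyde
Conditions: activated MnO2 (excess), CH2Cl2, rt
Reagents that add atoms: none
Why: Heterogeneous MnO2 oxidation of a benzylic alcohol should stop at the aldehyde and leave the four aryl bromides untouched.

Step 4
Reactants: 7 2,3,4,5-tetrabromobenzaldehyde
Product: 9 2,3,5-tribromo-4-methoxybenzaldehyde, via sodium Meisenheimer adduct 8 (not isolated)
Conditions: NaOMe (1.05 equiv), MeOH–THF, 0 to 40 °C
Reagents that add atoms: sodium methoxide, [Na+].[O-]C
Why: Nucleophilic aromatic substitution by addition–elimination (SNAr) should occur at the carbon para to the formyl group, where the σ-complex 8 is stabilised as a formyl enolate and by two ortho bromines plus one meta bromine, whereas the competing ortho carbon has only one ortho and one meta bromine and a deactivating para bromine, and the hydrogen-bonded, non-chelated methoxide in methanol further favours para attack, one equivalent of base at moderate temperature guarding against a second substitution.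

Step 5
Reactants: 9 2,3,5-tribromo-4-methoxybenzaldehyde
Product: 11 2,3,5-tribromo-4-hydroxybenzaldehyde, via aryloxydibromoborane 10 (not isolated)
Conditions: BBr3 (2.5 equiv), CH2Cl2, −78 to 0 °C; then H2O
Reagents that add atoms: none
Why: Lewis acid ether cleavage with BBr3 should proceed by coordination of boron to the twisted, di-ortho-brominated methoxy oxygen and SN2 attack of bromide on the methyl group to give the borate 10, which water hydrolyses to the phenol, while the formyl group is only complexed reversibly and returns on work-up.

Step 6
Reactants: 11 2,3,5-tribromo-4-hydroxybenzaldehyde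
Product: 12 2,3,6-tribromo-4-(hydroxymethyl)phenol
Conditions: NaBH4, THF–H2O, 0 °C; then aq. NH4Cl
Reagents that add atoms: none
Why: Hydride reduction of the aldehyde with NaBH4 should leave the aryl bromides alone, and a cold reaction followed by a mildly acidic, methanol-free work-up avoids ionisation of the para-hydroxybenzyl alcohol to a quinone methide.

**Compound list**

1 | tetrabromothiophene | Brc1sc(Br)c(Br)c1Br | starting material
2 | tetrabromothiophene 1-oxide (not isolated) | O=S1C(Br)=C(Br)C(Br)=C1Br | intermediate
3 | tetrabromothiophene 1,1-dioxide | O=S1(=O)C(Br)=C(Br)C(Br)=C1Br | intermediate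
4 | propargyl alcohol (prop-2-yn-1-ol) | C#CCO | starting material
5 | 1,2,3,4-tetrabromo-5-(hydroxymethyl)-7-thiabicyclo[2.2.1]hepta-2,5-diene 7,7-dioxide (racemic, not isolated) | OCC1=CC2(Br)C(Br)=C(Br)C1(Br)S2(=O)=O | intermediate
6 | (2,3,4,5-tetrabromophenyl)methanol | OCc1cc(Br)c(Br)c(Br)c1Br | intermediate
7 | 2,3,4,5-tetrabromobenzaldehyde | O=Cc1cc(Br)c(Br)c(Br)c1Br | intermediate
8 | sodium (2,3,4,5-tetrabromo-4-methoxycyclohexa-2,5-dien-1-ylidene)methanolate, the Meisenheimer adduct of methoxide at C4 of 7 (not isolated) | [Na+].[O-]C=C1C=C(Br)C(Br)(OC)C(Br)=C1Br | intermediate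
9 | 2,3,5-tribromo-4-methoxybenzaldehyde | COc1c(Br)cc(C=O)c(Br)c1Br | intermediate
10 | dibromo(2,3,6-tribromo-4-formylphenoxy)borane (not isolated) | O=Cc1cc(Br)c(OB(Br)Br)c(Br)c1Br | intermediate
11 | 2,3,5-tribromo-4-hydroxybenzaldehyde | O=Cc1cc(Br)c(O)c(Br)c1Br | intermediate
12 | 2,3,6-tribromo-4-(hydroxymethyl)phenol | OCc1cc(Br)c(O)c(Br)c1Br | target

**Count**

Total step count: 6. Longest linear sequence: 6 steps (1 to 12; propargyl alcohol 4 enters in step 2).

**Steps most likely to fail**

Step 4. Methoxide may attack ortho instead of para to the formyl group. It may also add reversibly to the formyl group, which switches off the activation, or cause base-induced loss of the formyl group. The fallback replaces the formyl group by a cyano group, which alkoxide cannot mask in this way and which directs substitution in polyhalobenzonitriles to the para position. Setting out from 7, condensation with NH2OH·HCl and dehydration in refluxing HCO2H buffered with HCO2Na would pass through 2,3,4,5-tetrabromobenzaldehyde oxime F1 (not isolated) and give 2,3,4,5-tetrabromobenzonitrile F2. NaOMe in MeOH–THF would then give 2,3,5-tribromo-4-methoxybenzonitrile F3. Reduction with i-Bu2AlH in toluene at −78 °C and hydrolysis with aqueous HCl, through 2,3,5-tribromo-4-methoxybenzaldimine F4 (not isolated), would come back to the route at aldehyde 9.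

Step 2. The unactivated terminal alkyne may add too slowly, so that thermal decomposition of the sulfone diene or conjugate addition of the free hydroxyl group takes over. The fallback uses an alkene, a more willing dienophile towards tetrahalothiophene dioxides, and aromatises afterwards. Setting out from 3, allyl alcohol in toluene at 60–80 °C would give 1,2,3,4-tetrabromo-5-(hydroxymethyl)-7-thiabicyclo[2.2.1]hept-2-ene 7,7-dioxide F5 (not isolated). Loss of SO2 would give racemic (2,3,4,5-tetrabromocyclohexa-2,4-dien-1-yl)methanol F6. Dehydrogenation with 2,3-dichloro-5,6-dicyano-1,4-benzoquinone (DDQ) in hot chlorobenzene would come back to the route at 6.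

Step 5. BBr3 may attack the formyl group (geminal bromination) or cleave the flanked ether incompletely. The fallback avoids the methyl ether by introducing the oxygen with a hydroxide surrogate. Setting out from 7, the sodium alkoxide of 2-(methylsulfonyl)ethanol (NaH, DMF, 0 °C to rt) would substitute the para bromine to give 2,3,5-tribromo-4-[2-(methylsulfonyl)ethoxy]benzaldehyde F7 (not isolated). Under the basic conditions this ether fragments by E1cB elimination to the phenoxide and methyl vinyl sulfone, and acidification would come back to the route at 11.

**Further compounds**

F1 | step 4 | 2,3,4,5-tetrabromobenzaldehyde oxime | O/N=C/c1cc(Br)c(Br)c(Br)c1Br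
F2 | step 4 | 2,3,4,5-tetrabromobenzonitrile | N#Cc1cc(Br)c(Br)c(Br)c1Br
F3 | step 4 | 2,3,5-tribromo-4-methoxybenzonitrile | COc1c(Br)cc(C#N)c(Br)c1Br
F4 | step 4 | 2,3,5-tribromo-4-methoxybenzaldimine | N=Cc1cc(Br)c(OC)c(Br)c1Br
F5 | step 2 | 1,2,3,4-tetrabromo-5-(hydroxymethyl)-7-thiabicyclo[2.2.1]hept-2-ene 7,7-dioxide (racemic) | OCC1CC2(Br)C(Br)=C(Br)C1(Br)S2(=O)=O
F6 | step 2 | (2,3,4,5-tetrabromocyclohexa-2,4-dien-1-yl)methanol (racemic) | OCC1CC(Br)=C(Br)C(Br)=C1Br
F7 | step 5 | 2,3,5-tribromo-4-[2-(methylsulfonyl)ethoxy]benzaldehyde | CS(=O)(=O)CCOc1c(Br)cc(C=O)c(Br)c1Br
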